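In the first minutes of these flasks X is already up, so that is when you must start to look.

| flask | Z | E | J | remark | time |
|---|---|---|---|---|---|
| spring | 0.20 M | 0.50 M | 0.20 M | run made earlier |  |
| autumn | 0.28 M | 0.50 M | 0.20 M | run made earlier |  |
| noon | 0.44 M | 0.50 M | 0.20 M | run made earlier |  |
| dusk | 0.20 M | 0.25 M | 0.20 M | run made earlier |  |
| red | 0.20 M | 0.500 M | 0.200 M (fed, over 2.0 h) | all else is in the flask from the start; the feed brings no volume worth counting | 2.5 h |
| teal | 0.20 M | 0.500 M | 0.200 M | everything together at the start | 2.5 h |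
| violet | 0.20 M | 0.500 M (fed, over 2.0 h) | 0.200 M | all else is in the flask from the start; the feed brings no volume worth counting | 2.5 h |

| run | time / h | X / % | D / % |
|---|---|---|---|
| spring | 0.200 | 13.4 | 7.7 |
| spring | 0.333 | 12.0 | 14.4 |
| spring | 0.500 | 10.9 | 17.5 |
| spring | 0.833 | 8.2 | 25.3 |
| spring | 1.50 | 7.0 | 35.8 |
| spring | 2.50 | 5.0 | 47.4 |
| autumn | 0.250 | 11.0 | 8.5 |
| autumn | 0.417 | 11.0 | 15.1 |
| autumn | 0.667 | 8.4 | 21.3 |
| autumn | 1.00 | 6.7 | 24.9 |
| autumn | 2.00 | 6.0 | 40.3 |
| autumn | 3.00 | 6.0 | 46.3 |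
| noon | 0.250 | 11.9 | 10.8 |
| noon | 0.417 | 11.2 | 16.4 |
| noon | 0.667 | 8.2 | 19.7 |
| noon | 1.00 | 6.8 | 23.9 |
| noon | 2.00 | 6.9 | 33.3 |
| noon | 3.00 | 3.7 | 37.5 |
| dusk | 0.250 | 5.9 | 11.1 |
| dusk | 0.417 | 4.8 | 17.5 |
| dusk | 0.833 | 3.5 | 30.3 |
| dusk | 1.50 | 3.8 | 41.4 |
| dusk | 3.00 | 3.6 | 55.9 |

(each reading ± 1 percentage point)



1. the best flask by share of X in X plus D; "all alike" if 1.5 percentage points covers them all (red / teal / violet / all alike)
2. share of X in X plus D at the end, red
3. share of X in X plus D at the end, teal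
4. share of X in X plus D at the end, violet

Teal is the spring recipe again, so spring's readings show you teal's run in advance. Spring has X at 13.4% by 0.200 h, while dusk, with 0.25 M of E in place of 0.50 M, has 5.9% by 0.250 h: X comes early and goes with E. Spring's X readings then fall fast, to 8.2% by 0.833 h, and more gently after that, 7.0% by 1.50 h and 5.0% by 2.50 h, while its D keeps climbing, so watch D through the long middle of the run.

Spring's first D reading, 7.7% in 0.200 h at 0.20 M of J, gives a pace (a second-order rate constant, as read) of 1.93 M⁻¹ h⁻¹. One over the pace times the partner's concentration is a time, 2.60 h at cJ = 0.200 M: the D clock. It is about as long as the 2.5 h of the run, so D has time to grow large.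

Red's J comes in steadily over 2.0 h, so even with none used its mean over the feed is half the charge. The clock then reads 5.19 h, longer than the run, so I expect red's D to lag. Violet has its E thinly fed, with J all there from the start, so I liken it to dusk, whose last readings give a share of 6.05%, against 9.54% for spring at its last.

The forecast names red, with 15% for red, 10% for teal and 10% for violet, on the ground that “slow J lowers D”. Its violet stands above my dusk figure.

Red gives 15.0%, teal 11.1% and violet 7.85%, so red leads. At the end red holds 36.1% of D against 46.6% in teal.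

    Z + E → X (k = 9.22 × 10⁻⁴ M⁻¹ s⁻¹)
    J + E → G (k = 3.60 × 10⁻⁴ M⁻¹ s⁻¹)
    Z + J → D (k = 8.00 × 10⁻⁴ M⁻¹ s⁻¹)
    E → L (k = 0.00152 s⁻¹)
    X ⇌ Q (K = 2.72, k = 7.22 × 10⁻⁴ s⁻¹)

Teal's J averages 0.130 M over the first 2.0 h, which stretches its clock to 3.99 h. A neighbour of violet with 0.80 M of Z has Z as the partner, so the clock for J reads 0.649 h, shorter than the run, and that flask ends with 1.51% of its J.

The data come from a simulation with made-up constants; scatter was added.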